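**Per hour.** Per hour is the unit in which I follow E, the product of Z with dissolved gas J, and Z itself is at 0% at the first reading of Friday's run, which is the flask asked about.

in all of them: L 28 mM (held)
- Friday's: Z 0.40 M; the very flask that is asked about, followed so far
- Tuesday's: Z 0.27 M; run made earlier
- flask: Z 0.40 M; time 2.5 h

Friday's run (percent of the Z charged)

| time / min | E / % | Z / % |
|---|---|---|
| 2.50 | 29.0 | 0 |
| 6.00 | 28.0 | 0 |
| 12.0 | 27.5 | 1.4 |
| 20.0 | 26.2 | 0 |
| 25.0 | 24.5 | 0.5 |

Tuesday's run (percent of the Z charged)

| time / h | E / % | Z / % |
|---|---|---|
| 0.200 | 33.1 | 0 |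
| 0.417 | 29.6 | 0.6 |
| 0.667 | 26.5 | 0.5 |
| 1.33 | 20.1 | 0 |
| 2.50 | 12.5 | 0 |

(standard deviation of a reading: 0.5 percentage points)

- at the start none of J is dissolved
- what may be going on: 2 J -> X; L <-> J; Z -> Q; J + E -> D; Z + J -> E

- the moment within 2.5 h at which there is most E, in min
- the amount of E, in percent of the Z charged, at that time

**Bench rule.** Tuesday's first and last readings give 0.423 /h, the decay constant kE of E, the natural logarithm of the fall in E over the time it took. Friday's shorter run gives 0.450 /h, so I treat the loss of E as pseudo-first-order, with J steady. The rule is to run this line back to the start: Friday's first reading then gives 29.5%, my peak. Over 2.5 h the line keeps a fraction 34.7% of E.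

**Its border.** Up to the first reading, at 2.50 min, the line falls by 0.52 percentage points, and a reading scatters by 0.5 points. So I can place the peak before that reading, but no closer.

**The forecast.** It gives 29.3% at 1.5 min, lower than my 29.5%, and says of the time: “The data do not resolve this time well.”

**The flask.** It gives 28.8% at 1.65 min, and the forecast stands.

    2 J → X (k = 0.186 /M/s)
    L ⇌ J, rate k2*(csat - [J]) (kL = 0.0666 /s)
    Z → Q (k = 0.0296 /s)
    J + E → D (k = 0.00473 /M/s)
    Z + J → E (k = 8.99 /M/s)

**What stands.** In the flask asked about, Z has a half-life of 0.39 min by the passing into Q alone, while kE, read from Tuesday's run, gives E a half-life of 98.2 min, which is 252 times longer; in that flask Q stands at 71.1% at the peak and at 71.1% at 2.50 h, while E falls to 10.3% against the 9.99% that kE gives. The neighbour flask with 0.16 M of Z peaks at 44.1%, and from that peak kE gives 15.3% at the end, where that flask holds 15.6%.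

The readings were generated by integration for an exercise; scatter was added.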